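**Retrosynthetic overview**

1. The target is taken back to its 6-ketone (acetylation, desilylation, hydride delivery from the α face at C6), and the ketone to a 6-nitro decalin (Nef reaction).
2. The nitro decalin comes from an acyclic nitro triene by one intramolecular Diels–Alder reaction that forms C5–C10 and C6–C7 and so closes rings A and B together.
3. Enabling feature: ring B (C5–C6–C7–C8=C9–C10) is a cyclohexene whose C8=C9 double bond lies between C7 and C10, the retron of a [4+2] addition of diene C7=C8–C9=C10 to dienophile C5=C6. The oxygen on C7 makes the diene a 1-silyloxy diene, the oxygen-bearing C6 can first carry an activating nitro group, and C1–C4 of ring A are the four-atom tether.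
4. The triene comes from a homoallylic alcohol, and this from a tetrasubstituted enoate whose C9=C10 geometry is fixed by syn-carbocupration/iodination of ethyl but-2-ynoate and a B-alkyl Suzuki coupling.
5. Building blocks: isobutyronitrile and 1-bromo-3-chloropropane (C1–C5, C18, C19), (Z)-3-methylpent-2-en-4-yn-1-ol (C11–C16), ethyl but-2-ynoate (C8–C10, C20), methyllithium (C7, C17), nitromethane (C6).

Key step: step 16

**Remarks**

- Labdane numbering is used: ring A = C1–C5 and C10, ring B = C5–C10, side chain C11–C16 on C9, C17 on C8, C18/C19 on C4, C20 on C10.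
- In names, R = (3Z)-5-{[tert-butyl(diphenyl)silyl]oxy}-3-methylpent-3-en-1-yl; TBS = tert-butyl(dimethyl)silyl; TBDPS = tert-butyl(diphenyl)silyl.
- C8 (steps 10–14) and the carbinol carbon of the nitro alcohol (step 12) are carried as stereoisomer mixtures, because both become trigonal before the key step.
- Assumption: the sense of induction of the thiourea in step 16 cannot be predicted safely, so the antipode that gives the (5S,10S) series is to be found by trial; both antipodes are available.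

**Route**

Step 1
Reactants: 1 isobutyronitrile; 2 1-bromo-3-chloropropane
Product: 4 5-chloro-2,2-dimethylpentanenitrile, via lithiated nitrile 3 (not isolated)
Conditions: LiN(i-Pr)2, THF, −78 °C; then 2, −78 °C to rt
Reagents that add atoms: none
Why: SN2 alkylation of the nitrile-stabilised carbanion goes at the bromide end of the dihalide, because bromide leaves far faster than chloride, and builds the quaternary C4 with its two methyl groups.

Step 2
Reactants: 4 5-chloro-2,2-dimethylpentanenitrile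
Product: 6 5-chloro-2,2-dimethylpentanal, via aluminium aldimine 5 (not isolated)
Conditions: i-Bu2AlH, CH2Cl2, −78 °C; then 1 M HCl, 0 °C
Reagents that add atoms: water, O
Why: Hydride reduction of a nitrile with i-Bu2AlH stops at the aluminium aldimine, which hydrolyses to the aldehyde on acidic work-up, the alkyl chloride being inert.

Step 3
Reactants: 6 5-chloro-2,2-dimethylpentanal
Product: 7 2-(5-chloro-2-methylpentan-2-yl)-1,3-dioxolane
Conditions: ethylene glycol, p-TsOH (cat.), toluene, reflux, Dean–Stark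
Reagents that add atoms: ethylene glycol, OCCO
Why: Acid-catalysed acetalisation with azeotropic removal of water masks the aldehyde for the Grignard, organocopper and methyllithium steps.

Step 4
Reactants: 8 (2Z)-3-methylpent-2-en-4-yn-1-ol
Product: 9 tert-butyl{[(2Z)-3-methylpent-2-en-4-yn-1-yl]oxy}diphenylsilane
Conditions: t-BuPh2SiCl, imidazole, CH2Cl2, 0 °C to rt
Reagents that add atoms: tert-butyl(chloro)diphenylsilane, CC(C)(C)[Si](Cl)(c1ccccc1)c1ccccc1
Why: Silyl ether formation at the primary allylic alcohol leaves untouched the Z double bond of the purchased enynol, which becomes the C13=C14 geometry of the target.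

Step 5
Reactants: 9 tert-butyl{[(2Z)-3-methylpent-2-en-4-yn-1-yl]oxy}diphenylsilane
Product: 10 tert-butyl{[(2Z)-3-methylpenta-2,4-dien-1-yl]oxy}diphenylsilane
Conditions: H2 (1 atm), Pd/CaCO3 poisoned with Pb(OAc)2, quinoline, hexane, rt
Reagents that add atoms: none
Why: Semihydrogenation on the poisoned palladium catalyst (Lindlar reduction) takes the terminal alkyne to the vinyl group and stops there, the trisubstituted Z alkene being far less reactive.

Step 6
Reactants: 7 2-(5-chloro-2-methylpentan-2-yl)-1,3-dioxolane; 11 ethyl but-2-ynoate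
Product: 15 ethyl (2Z)-7-(1,3-dioxolan-2-yl)-2-iodo-3,7-dimethyloct-2-enoate, via Grignard reagent 12 (not isolated), via alkylcopper reagent 13 (not isolated), via alkenylcopper species 14 (not isolated)
Conditions: Mg, THF, reflux; CuBr·SMe2, THF, −78 to −40 °C; 11, −78 °C; I2, −78 to 0 °C
Reagents that add atoms: iodine, II
Why: Organocopper conjugate addition to a 2-alkynoate is a syn carbocupration that puts the new alkyl group and copper cis, and the alkenylcopper, configurationally stable at −78 °C in THF, is iodinated with retention, which fixes the tetrasubstituted alkene with the ester carbon (C8) cis to the C20 methyl group.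

Step 7
Reactants: 10 tert-butyl{[(2Z)-3-methylpenta-2,4-dien-1-yl]oxy}diphenylsilane; 15 ethyl (2Z)-7-(1,3-dioxolan-2-yl)-2-iodo-3,7-dimethyloct-2-enoate
Product: 17 ethyl (2E)-7-(1,3-dioxolan-2-yl)-3,7-dimethyl-2-R-oct-2-enoate, via alkylborane 16 (not isolated)
Conditions: 10, 9-BBN, THF, 0 °C to rt; then 15, Pd(dppf)Cl2 (cat.), AsPh3, Cs2CO3, DMF/H2O, rt
Reagents that add atoms: none
Why: B-alkyl Suzuki–Miyaura coupling, in which 9-BBN hydroborates only the monosubstituted terminal double bond of the diene (anti-Markovnikov) and the alkylborane replaces iodide with retention of the double-bond geometry, so that C11 ends cis to C1.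

Step 8
Reactants: 17 ethyl (2E)-7-(1,3-dioxolan-2-yl)-3,7-dimethyl-2-R-oct-2-enoate
Product: 18 (3E)-8-(1,3-dioxolan-2-yl)-2,4,8-trimethyl-3-R-non-3-en-2-ol
Conditions: MeLi, Et2O, −78 to 0 °C; aq. NH4Cl
Reagents that add atoms: methyllithium, [Li]C
Why: Double 1,2-addition of methyllithium to the ester gives the tertiary allylic alcohol that carries the future C7 and C17, the acetal and silyl ether being inert.

Step 9
Reactants: 18 (3E)-8-(1,3-dioxolan-2-yl)-2,4,8-trimethyl-3-R-non-3-en-2-ol
Product: 19 2-[(6E)-2,6,8-trimethyl-7-R-nona-6,8-dien-2-yl]-1,3-dioxolane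
Conditions: Burgess reagent (MeO2CN(−)SO2N(+)Et3), toluene, 50 °C
Reagents that add atoms: none
Why: Burgess dehydration is a syn (Ei) elimination, and since C9 bears no hydrogen only a methyl hydrogen can be lost, so the isopropenyl diene is the single regiochemical outcome.

Step 10
Reactants: 19 2-[(6E)-2,6,8-trimethyl-7-R-nona-6,8-dien-2-yl]-1,3-dioxolane
Product: 21 (3E)-8-(1,3-dioxolan-2-yl)-2,4,8-trimethyl-3-R-non-3-en-1-ol, via alkylborane 20 (not isolated)
Conditions: 9-BBN, THF, 0 °C to rt; then NaOH, H2O2, 0 °C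
Reagents that add atoms: hydrogen peroxide, OO
Why: Hydroboration–oxidation with bulky 9-BBN is anti-Markovnikov and selective for the 1,1-disubstituted terminal alkene over the tetrasubstituted and trisubstituted ones, the new centre C8 forming as a racemate that is lost in step 15.

Step 11
Reactants: 21 (3E)-8-(1,3-dioxolan-2-yl)-2,4,8-trimethyl-3-R-non-3-en-1-ol
Product: 22 (6E)-9-hydroxy-2,2,6,8-tetramethyl-7-R-non-6-enal
Conditions: p-TsOH·H2O (cat.), acetone/H2O, 40 °C
Reagents that add atoms: water, O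
Why: Acid-catalysed acetal hydrolysis frees the neopentyl aldehyde (C5) under conditions that the primary TBDPS ether tolerates.

Step 12
Reactants: 22 (6E)-9-hydroxy-2,2,6,8-tetramethyl-7-R-non-6-enal; 23 nitromethane
Product: 24 (7E)-3,3,7,9-tetramethyl-1-nitro-8-R-dec-7-ene-2,10-diol
Conditions: 23 (excess), DBU (cat.), THF, 0 °C to rt
Reagents that add atoms: none
Why: Henry (nitroaldol) addition of nitromethane to the non-enolisable aldehyde brings in C6 with its nitro group, the diastereomer mixture being of no consequence.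

Step 13
Reactants: 24 (7E)-3,3,7,9-tetramethyl-1-nitro-8-R-dec-7-ene-2,10-diol
Product: 27 (3E,9E)-2,4,8,8-tetramethyl-10-nitro-3-R-deca-3,9-dien-1-ol, via bis(trifluoroacetate) 25 (not isolated), via nitroalkene trifluoroacetate 26 (not isolated)
Conditions: (CF3CO)2O, Et3N, CH2Cl2, −10 °C; then MeOH, aq. NaHCO3, rt
Reagents that add atoms: none
Why: Trifluoroacetylation of both hydroxyl groups is followed by base-induced E1cB loss of trifluoroacetate from the β-nitro ester to the thermodynamically preferred (E)-nitroalkene, and the labile primary trifluoroacetate is methanolysed in the bicarbonate work-up.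

Step 14
Reactants: 27 (3E,9E)-2,4,8,8-tetramethyl-10-nitro-3-R-deca-3,9-dien-1-ol
Product: 28 (3E,9E)-2,4,8,8-tetramethyl-10-nitro-3-R-deca-3,9-dienal
Conditions: Dess–Martin periodinane, NaHCO3, CH2Cl2, 0 °C; used crude
Reagents that add atoms: none
Why: Buffered Dess–Martin oxidation of the primary alcohol leaves the nitroalkene alone and should not move the β,γ double bond into conjugation.

Step 15
Reactants: 28 (3E,9E)-2,4,8,8-tetramethyl-10-nitro-3-R-deca-3,9-dienal
Product: 29 tert-butyl{[(1E,3E,9E)-2,4,8,8-tetramethyl-10-nitro-3-R-deca-1,3,9-trien-1-yl]oxy}dimethylsilane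
Conditions: t-BuMe2SiOTf, Et3N, CH2Cl2, −78 °C; rapid filtration through Et3N-deactivated silica
Reagents that add atoms: tert-butyldimethylsilyl trifluoromethanesulfonate, CC(C)(C)[Si](C)(C)OS(=O)(=O)C(F)(F)F
Why: Soft enolisation and O-silylation can remove only the doubly activated C8–H, so the dienol ether forms regiospecifically with the C9=C10 geometry unchanged, and the silyloxy group should settle trans to the bulky C9 substituent (1E, oxygen outside).

Step 16
Reactants: 29 tert-butyl{[(1E,3E,9E)-2,4,8,8-tetramethyl-10-nitro-3-R-deca-1,3,9-trien-1-yl]oxy}dimethylsilane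
Product: 30 (5S,10S)-6α-nitro-7α-(TBS-oxy)-15-(TBDPS-oxy)labda-8,13(Z)-diene (trans-decalin, 5α-H, 10β-methyl)
Conditions: 1,1'-(trans-cyclohexane-1,2-diyl)bis{3-[3,5-bis(trifluoromethyl)phenyl]thiourea} (20 mol %, antipode giving 30, see remarks), toluene (0.01 M), −20 °C to rt
Reagents that add atoms: none
Why: Proposed new method: a concerted, asynchronous normal-demand intramolecular Diels–Alder reaction (type 1 tether) in which the electron-rich 1-silyloxy diene C7=C8–C9=C10 adds to the nitroalkene C5=C6, whose LUMO is lowered by double hydrogen bonding of the chiral bis-thiourea to the nitro group while the catalyst shields one enantiotopic face of the dienophile; the closest known reactions are the thermal intramolecular Diels–Alder cyclisation of (E)-1-nitrodeca-1,7,9-trienes to trans-fused decalins and the intermolecular thiourea-catalysed enantioselective [4+2] additions of nitroalkenes to electron-rich dienes. Ring A (C1–C5, C10) closes as the tether ring of the cycloaddition through the C5–C10 bond, and ring B (C5–C10) is the cyclohexene ring of the [4+2] addition itself, closed by both new bonds with the new C8=C9 double bond between C7 and C10. C7 and C10 are set relative to each other by the diene geometry (suprafacial addition with the silyloxy group and the tether both outside and the C20 methyl inside, hence 7α-O and 10β-methyl), C5 by the chair-like anti folding of the tether that puts the (E)-nitro group endo and gives the trans ring fusion, C6 (nitro α) by the E geometry of the dienophile, and the absolute configuration by the catalyst. The step needs trans over cis fusion, which the endo preference of the nitro group and the chair tether with its gem-dimethyl group (Thorpe–Ingold effect) should secure, and it needs the C10-to-C5 and C7-to-C6 regiochemistry, which the tether and the matching polarity (donor oxygen on C7 next to the acceptor carbon C6) both enforce. It also needs the cycloaddition to outrun the uncatalysed pathway and a [1,5]-hydrogen shift of the cis-methyl diene, which the high reactivity of the nitroalkene at low temperature should allow.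

Step 17
Reactants: 30 (5S,10S)-6α-nitro-7α-(TBS-oxy)-15-(TBDPS-oxy)labda-8,13(Z)-diene
Product: 32 (5S,10S)-7α-(TBS-oxy)-15-(TBDPS-oxy)labda-8,13(Z)-dien-6-one, via sodium nitronate 31 (not isolated)
Conditions: NaOMe, MeOH, 0 °C; then TiCl3, NH4OAc, H2O/THF, 0 °C to rt
Reagents that add atoms: water, O
Why: Nef reaction in its reductive form, in which the nitronate is reduced by buffered trivalent titanium and hydrolysed to the ketone at pH 5–6, where the α-silyloxy β,γ-unsaturated ketone should neither epimerise at C5 or C7 nor conjugate.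

Step 18
Reactants: 32 (5S,10S)-7α-(TBS-oxy)-15-(TBDPS-oxy)labda-8,13(Z)-dien-6-one
Product: 33 (5S,10S)-7α-(TBS-oxy)-15-(TBDPS-oxy)labda-8,13(Z)-dien-6β-ol
Conditions: NaBH4, MeOH/THF, −40 °C
Reagents that add atoms: none
Why: In this hydride reduction the β face of C6 is blocked by the syn-axial methyl groups on C4 and C10, so hydride should enter from the α face and give the axial 6β alcohol, as in the reduction of 7α-substituted 6-oxo steroids to trans-diaxial 6β-ols.

Step 19
Reactants: 33 (5S,10S)-7α-(TBS-oxy)-15-(TBDPS-oxy)labda-8,13(Z)-dien-6β-ol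
Product: 34 (5S,10S)-6β-acetoxy-7α-(TBS-oxy)-15-(TBDPS-oxy)labda-8,13(Z)-diene
Conditions: Ac2O, DMAP, pyridine, 60 °C
Reagents that add atoms: acetic anhydride, CC(=O)OC(C)=O
Why: DMAP-catalysed acylation at elevated temperature is needed for the hindered axial 6β-hydroxyl group, which is the only free hydroxyl in the molecule.

Step 20
Reactants: 34 (5S,10S)-6β-acetoxy-7α-(TBS-oxy)-15-(TBDPS-oxy)labda-8,13(Z)-diene
Product: 35 [(1S,2S,4aS,8aS)-2-hydroxy-4-[(3Z)-5-hydroxy-3-methylpent-3-en-1-yl]-3,4a,8,8-tetramethyl-1,2,4a,5,6,7,8,8a-octahydronaphthalen-1-yl] acetate (6β-acetoxylabda-8,13(Z)-diene-7α,15-diol)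
Conditions: Bu4NF, AcOH, THF, rt to 40 °C
Reagents that add atoms: none
Why: Fluoride-mediated cleavage of both silyl ethers under acetic acid buffering keeps the medium near neutral, and acetyl migration from O6 to O7 is geometrically disfavoured in the trans-diaxial arrangement.

**Compound list**

1 | isobutyronitrile | CC(C)C#N | starting material
2 | 1-bromo-3-chloropropane | ClCCCBr | starting material
3 | lithiated isobutyronitrile | [Li]C(C)(C)C#N | intermediate
4 | 5-chloro-2,2-dimethylpentanenitrile | N#CC(C)(C)CCCCl | intermediate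
5 | N-(diisobutylaluminio) aldimine of 5-chloro-2,2-dimethylpentanal | ClCCCC(C)(C)C=N[Al](CC(C)C)CC(C)C | intermediate
6 | 5-chloro-2,2-dimethylpentanal | O=CC(C)(C)CCCCl | intermediate
7 | 2-(5-chloro-2-methylpentan-2-yl)-1,3-dioxolane | ClCCCC(C)(C)C1OCCO1 | intermediate
8 | (2Z)-3-methylpent-2-en-4-yn-1-ol | C#C/C(C)=C\CO | starting material
9 | tert-butyl{[(2Z)-3-methylpent-2-en-4-yn-1-yl]oxy}diphenylsilane | C#C/C(C)=C\CO[Si](c1ccccc1)(c1ccccc1)C(C)(C)C | intermediate
10 | tert-butyl{[(2Z)-3-methylpenta-2,4-dien-1-yl]oxy}diphenylsilane | C=C/C(C)=C\CO[Si](c1ccccc1)(c1ccccc1)C(C)(C)C | intermediate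
11 | ethyl but-2-ynoate | CCOC(=O)C#CC | starting material
12 | [4-(1,3-dioxolan-2-yl)-4-methylpentyl]magnesium chloride | Cl[Mg]CCCC(C)(C)C1OCCO1 | intermediate
13 | [4-(1,3-dioxolan-2-yl)-4-methylpentyl]copper | [Cu]CCCC(C)(C)C1OCCO1 | intermediate
14 | ethyl (2Z)-2-cuprio-7-(1,3-dioxolan-2-yl)-3,7-dimethyloct-2-enoate | CCOC(=O)/C([Cu])=C(\C)CCCC(C)(C)C1OCCO1 | intermediate
15 | ethyl (2Z)-7-(1,3-dioxolan-2-yl)-2-iodo-3,7-dimethyloct-2-enoate | CCOC(=O)/C(I)=C(\C)CCCC(C)(C)C1OCCO1 | intermediate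
16 | 9-[(3Z)-5-(TBDPS-oxy)-3-methylpent-3-en-1-yl]-9-borabicyclo[3.3.1]nonane | CC(C)(C)[Si](OC/C=C(C)\CCB1C2CCCC1CCC2)(c1ccccc1)c1ccccc1 | intermediate
17 | ethyl (2E)-7-(1,3-dioxolan-2-yl)-3,7-dimethyl-2-R-oct-2-enoate | CCOC(=O)/C(CC/C(C)=C\CO[Si](c1ccccc1)(c1ccccc1)C(C)(C)C)=C(\C)CCCC(C)(C)C1OCCO1 | intermediate
18 | (3E)-8-(1,3-dioxolan-2-yl)-2,4,8-trimethyl-3-R-non-3-en-2-ol | CC(C)(O)/C(CC/C(C)=C\CO[Si](c1ccccc1)(c1ccccc1)C(C)(C)C)=C(\C)CCCC(C)(C)C1OCCO1 | intermediate
19 | 2-[(6E)-2,6,8-trimethyl-7-R-nona-6,8-dien-2-yl]-1,3-dioxolane | C=C(C)/C(CC/C(C)=C\CO[Si](c1ccccc1)(c1ccccc1)C(C)(C)C)=C(\C)CCCC(C)(C)C1OCCO1 | intermediate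
20 | B-alkyl-9-BBN adduct of 19 (boron on C7) | CC(CB1C2CCCC1CCC2)/C(CC/C(C)=C\CO[Si](c1ccccc1)(c1ccccc1)C(C)(C)C)=C(\C)CCCC(C)(C)C1OCCO1 | intermediate
21 | (3E)-8-(1,3-dioxolan-2-yl)-2,4,8-trimethyl-3-R-non-3-en-1-ol | OCC(C)/C(CC/C(C)=C\CO[Si](c1ccccc1)(c1ccccc1)C(C)(C)C)=C(\C)CCCC(C)(C)C1OCCO1 | intermediate
22 | (6E)-9-hydroxy-2,2,6,8-tetramethyl-7-R-non-6-enal | OCC(C)/C(CC/C(C)=C\CO[Si](c1ccccc1)(c1ccccc1)C(C)(C)C)=C(\C)CCCC(C)(C)C=O | intermediate
23 | nitromethane | C[N+](=O)[O-] | starting material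
24 | (7E)-3,3,7,9-tetramethyl-1-nitro-8-R-dec-7-ene-2,10-diol | OCC(C)/C(CC/C(C)=C\CO[Si](c1ccccc1)(c1ccccc1)C(C)(C)C)=C(\C)CCCC(C)(C)C(O)C[N+](=O)[O-] | intermediate
25 | bis(trifluoroacetate) of 24 | FC(F)(F)C(=O)OCC(C)/C(CC/C(C)=C\CO[Si](c1ccccc1)(c1ccccc1)C(C)(C)C)=C(\C)CCCC(C)(C)C(OC(=O)C(F)(F)F)C[N+](=O)[O-] | intermediate
26 | trifluoroacetate of 27 | FC(F)(F)C(=O)OCC(C)/C(CC/C(C)=C\CO[Si](c1ccccc1)(c1ccccc1)C(C)(C)C)=C(\C)CCCC(C)(C)/C=C/[N+](=O)[O-] | intermediate
27 | (3E,9E)-2,4,8,8-tetramethyl-10-nitro-3-R-deca-3,9-dien-1-ol | OCC(C)/C(CC/C(C)=C\CO[Si](c1ccccc1)(c1ccccc1)C(C)(C)C)=C(\C)CCCC(C)(C)/C=C/[N+](=O)[O-] | intermediate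
28 | (3E,9E)-2,4,8,8-tetramethyl-10-nitro-3-R-deca-3,9-dienal | O=CC(C)/C(CC/C(C)=C\CO[Si](c1ccccc1)(c1ccccc1)C(C)(C)C)=C(\C)CCCC(C)(C)/C=C/[N+](=O)[O-] | intermediate
29 | tert-butyl{[(1E,3E,9E)-2,4,8,8-tetramethyl-10-nitro-3-R-deca-1,3,9-trien-1-yl]oxy}dimethylsilane | CC(C)(C)[Si](C)(C)O/C=C(C)/C(CC/C(C)=C\CO[Si](c1ccccc1)(c1ccccc1)C(C)(C)C)=C(\C)CCCC(C)(C)/C=C/[N+](=O)[O-] | intermediate
30 | (5S,10S)-6α-nitro-7α-(TBS-oxy)-15-(TBDPS-oxy)labda-8,13(Z)-diene | [O-][N+](=O)[C@H]1[C@@H](O[Si](C)(C)C(C)(C)C)C(C)=C(CC/C(C)=C\CO[Si](c3ccccc3)(c3ccccc3)C(C)(C)C)[C@@]2(C)CCCC(C)(C)[C@H]12 | intermediate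
31 | sodium nitronate of 30 | [Na+].[O-][N+]([O-])=C1[C@@H](O[Si](C)(C)C(C)(C)C)C(C)=C(CC/C(C)=C\CO[Si](c3ccccc3)(c3ccccc3)C(C)(C)C)[C@@]2(C)CCCC(C)(C)[C@H]12 | intermediate
32 | (5S,10S)-7α-(TBS-oxy)-15-(TBDPS-oxy)labda-8,13(Z)-dien-6-one | O=C1[C@@H](O[Si](C)(C)C(C)(C)C)C(C)=C(CC/C(C)=C\CO[Si](c3ccccc3)(c3ccccc3)C(C)(C)C)[C@@]2(C)CCCC(C)(C)[C@H]12 | intermediate
33 | (5S,10S)-7α-(TBS-oxy)-15-(TBDPS-oxy)labda-8,13(Z)-dien-6β-ol | O[C@@H]1[C@@H](O[Si](C)(C)C(C)(C)C)C(C)=C(CC/C(C)=C\CO[Si](c3ccccc3)(c3ccccc3)C(C)(C)C)[C@@]2(C)CCCC(C)(C)[C@H]12 | intermediate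
34 | (5S,10S)-6β-acetoxy-7α-(TBS-oxy)-15-(TBDPS-oxy)labda-8,13(Z)-diene | CC(=O)O[C@@H]1[C@@H](O[Si](C)(C)C(C)(C)C)C(C)=C(CC/C(C)=C\CO[Si](c3ccccc3)(c3ccccc3)C(C)(C)C)[C@@]2(C)CCCC(C)(C)[C@H]12 | intermediate
35 | [(1S,2S,4aS,8aS)-2-hydroxy-4-[(3Z)-5-hydroxy-3-methylpent-3-en-1-yl]-3,4a,8,8-tetramethyl-1,2,4a,5,6,7,8,8a-octahydronaphthalen-1-yl] acetate | CC(=O)O[C@@H]1[C@@H](O)C(C)=C(CC/C(C)=C\CO)[C@@]2(C)CCCC(C)(C)[C@H]12 | target

**Step count and risks**

Total step count: 20. Longest linear sequence: 18 (steps 1–3, then 6–20).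

Steps most likely to fail:

1. Step 16 (proposed new method). What may go wrong: insufficient enantiofacial discrimination by the hydrogen-bond donor, erosion of selectivity by the uncatalysed cycloaddition, or a [1,5]-hydrogen shift in the cis-methyl diene before ring closure. The fallback uses an established enantioselective intramolecular Diels–Alder reaction of a trienal; it sets out from 22 and comes back at 32. Hydroxy aldehyde 22 is heated with (triphenylphosphoranylidene)acetaldehyde in toluene to give (2E,8E)-11-hydroxy-4,4,8,10-tetramethyl-9-R-undeca-2,8-dienal F1. Dess–Martin oxidation gives the dialdehyde (2E,8E)-4,4,8,10-tetramethyl-9-R-undeca-2,8-dienedial F2. TBSOTf/Et3N silylates only the enolisable β,γ-unsaturated aldehyde (the enal has no γ-hydrogen) to give the silyloxy trienal F3. F3 is cyclised at −78 to −40 °C with a triflimide-activated o-tolyl CBS-type oxazaborolidine (antipode chosen as in step 16) to the 6α-formyl decalin F4, with the same endo, trans-fused course. Oxidative deformylation of this α-branched aldehyde with Cu(OAc)2, 2,2'-bipyridine, DABCO and O2 in DMF should give ketone 32.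

2. Step 17. What may go wrong: slow removal of the hindered axial C6–H by methoxide, or loss of silanolate from the nitronate by β-elimination. The fallback avoids the carbanion; it sets out from 30 and comes back at 32. Reduction of 30 with Zn dust in AcOH/THF should give the (5S,10S)-6α-amino-7α-(TBS-oxy)-15-(TBDPS-oxy)labda-8,13(Z)-diene F5. Oxidative deamination of F5 by transamination with 3,5-di-tert-butyl-1,2-benzoquinone (MeOH/THF, then aqueous oxalic acid) should give ketone 32.

3. Step 18. What may go wrong: hydride delivery from the β face, favoured electronically by the neighbouring pseudoaxial silyloxy group, leading to poor facial selectivity. The fallback uses hydroxyl-directed reduction; it sets out from 32 and comes back at 33. HF·pyridine in THF/pyridine removes the secondary TBS group but not the primary TBDPS group and gives the (5S,10S)-7α-hydroxy-15-(TBDPS-oxy)labda-8,13(Z)-dien-6-one F6. Me4NBH(OAc)3 in AcOH/MeCN at −20 °C delivers hydride intramolecularly from the α-oriented O7 to give the (5S,10S)-15-(TBDPS-oxy)labda-8,13(Z)-diene-6β,7α-diol F7. TBSOTf/2,6-lutidine at −78 °C should silylate only the accessible 7α-hydroxyl (the 6β-hydroxyl is syn-axial to two methyl groups) and give 33.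

Further compounds
F1 | step 16 | (2E,8E)-11-hydroxy-4,4,8,10-tetramethyl-9-R-undeca-2,8-dienal | OCC(C)/C(CC/C(C)=C\CO[Si](c1ccccc1)(c1ccccc1)C(C)(C)C)=C(\C)CCCC(C)(C)/C=C/C=O
F2 | step 16 | (2E,8E)-4,4,8,10-tetramethyl-9-R-undeca-2,8-dienedial | O=CC(C)/C(CC/C(C)=C\CO[Si](c1ccccc1)(c1ccccc1)C(C)(C)C)=C(\C)CCCC(C)(C)/C=C/C=O
F3 | step 16 | (2E,8E,10E)-11-(TBS-oxy)-4,4,8,10-tetramethyl-9-R-undeca-2,8,10-trienal | CC(C)(C)[Si](C)(C)O/C=C(C)/C(CC/C(C)=C\CO[Si](c1ccccc1)(c1ccccc1)C(C)(C)C)=C(\C)CCCC(C)(C)/C=C/C=O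
F4 | step 16 | (5S,10S)-6α-formyl-7α-(TBS-oxy)-15-(TBDPS-oxy)labda-8,13(Z)-diene | O=C[C@H]1[C@@H](O[Si](C)(C)C(C)(C)C)C(C)=C(CC/C(C)=C\CO[Si](c3ccccc3)(c3ccccc3)C(C)(C)C)[C@@]2(C)CCCC(C)(C)[C@H]12
F5 | step 17 | (5S,10S)-6α-amino-7α-(TBS-oxy)-15-(TBDPS-oxy)labda-8,13(Z)-diene | N[C@H]1[C@@H](O[Si](C)(C)C(C)(C)C)C(C)=C(CC/C(C)=C\CO[Si](c3ccccc3)(c3ccccc3)C(C)(C)C)[C@@]2(C)CCCC(C)(C)[C@H]12
F6 | step 18 | (5S,10S)-7α-hydroxy-15-(TBDPS-oxy)labda-8,13(Z)-dien-6-one | O=C1[C@@H](O)C(C)=C(CC/C(C)=C\CO[Si](c3ccccc3)(c3ccccc3)C(C)(C)C)[C@@]2(C)CCCC(C)(C)[C@H]12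
F7 | step 18 | (5S,10S)-15-(TBDPS-oxy)labda-8,13(Z)-diene-6β,7α-diol | O[C@@H]1[C@@H](O)C(C)=C(CC/C(C)=C\CO[Si](c3ccccc3)(c3ccccc3)C(C)(C)C)[C@@]2(C)CCCC(C)(C)[C@H]12
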